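**Plan**

1. Numbering follows the monomer, 7-acetyl-3,6,8-trihydroxy-4,4-dimethylnaphthalen-1(4H)-one: ring B is C1–C4, C4a, C8a; ring A is C4a, C5–C8, C8a.
2. The retrosynthesis cuts the two C2–CH2 bonds of the bridge (formaldehyde), then C6–C7 and C7–C8 of ring A, then C2–C3, C1–C8a and C4–C4a of ring B.
3. Enabling feature: C7 with its acetyl group is an acetone carbon between the oxygenated C6 and C8, so ring A is a glutaconic anhydride fused to ring B (C8 on C8a, C5–C6 on C4a) whose ring oxygen is exchanged for the CH2 carbon of isopropenyl acetate.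
4. Forward, the chain is joined first: an isobutyrate enolate adds to an allenedicarboxylate (quaternary C4), and acetyl chloride puts C1–C2 on C8a. Ring B then closes by dianion Claisen condensation, the anhydride ring by dehydration, ring A by the AlCl3 diacylation, and formaldehyde joins two monomers at C2.
5. Ring B is built from acyclic pieces so that the C4a and C8a arms are placed by connectivity and not by selective activation of one ring-B oxygen.
6. Stereochemistry: the target has no stereocentre; allene 2 is racemic and the alkene geometry of 5 and 7 is lost on ring closure.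

Key step: step 7

Assumption: in step 5 the diazoalkane methylates the C3 oxygen of 8 (the enol oxygen not hydrogen-bonded to the C8a ester); the C1-O isomer, if formed, would give the same compound 16 after step 8.

**Route**

Step 1
Reactants: 1 di-tert-butyl 3-oxopentanedioate
Product: 2 di-tert-butyl penta-2,3-dienedioate (racemic)
Conditions: 2-chloro-1,3-dimethylimidazolinium chloride, Et3N, CH2Cl2, 0 °C
Reagents that add atoms: none
Why: The chloroamidinium salt turns the enol of the 3-oxoglutarate into an O-amidinium enol ether that Et3N eliminates (β-elimination), the established one-step dehydration of 3-oxopentanedioates to allene-1,3-dicarboxylates.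

Step 2
Reactants: 2 di-tert-butyl penta-2,3-dienedioate; 3 methyl 2-methylpropanoate
Product: 5 di-tert-butyl 3-(1-methoxy-2-methyl-1-oxopropan-2-yl)pent-2-enedioate, via lithium ester enolate 4 (not isolated)
Conditions: 3, LiN(iPr)2, THF, −78 °C; then 2, −78 °C; sat. aq. NH4Cl at −78 °C
Reagents that add atoms: none
Why: Michael addition of the lithium ester enolate to the central sp carbon of the allene, which is β to both esters, should give the 3-substituted glutaconate and creates the quaternary C4 and the C4–C4a bond with no regiochemical alternative, the cold quench keeping diisopropylamine from adding to the allene.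

Step 3
Reactants: 5 di-tert-butyl 3-(1-methoxy-2-methyl-1-oxopropan-2-yl)pent-2-enedioate; 6 acetyl chloride
Product: 7 di-tert-butyl 2-acetyl-3-(1-methoxy-2-methyl-1-oxopropan-2-yl)pent-2-enedioate
Conditions: MgCl2, Et3N, MeCN, 0 °C; then 6, 0 °C to rt; 1 M aq. HCl work-up
Reagents that add atoms: none
Why: C-Acylation of a magnesium enolate (MgCl2/Et3N soft enolisation) by the acid chloride should acetylate the doubly activated glutaconate carbon, whose two termini are equivalent, placing C1–C2 on C8a, while the tert-butyl esters hold back the lactonisation of 2-acylglutaconates to 2-pyranones.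

Step 4
Reactants: 7 di-tert-butyl 2-acetyl-3-(1-methoxy-2-methyl-1-oxopropan-2-yl)pent-2-enedioate
Product: 8 tert-butyl 2-(2-tert-butoxy-2-oxoethyl)-3,3-dimethyl-4,6-dioxocyclohex-1-ene-1-carboxylate
Conditions: LiN(iPr)2 (3.2 equiv), THF, −78 to 0 °C; 1 M aq. HCl
Reagents that add atoms: none
Why: Intramolecular Claisen condensation of an acetoacetate-type dianion through its terminal carbon (C2) onto the CMe2 methyl ester, the only ester not conjugated to the anion, closes ring B (C2–C3, 6-exo-trig) and is driven by formation of the cyclic 1,3-diketonate.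

Step 5
Reactants: 8 tert-butyl 2-(2-tert-butoxy-2-oxoethyl)-3,3-dimethyl-4,6-dioxocyclohex-1-ene-1-carboxylate
Product: 9 tert-butyl 2-(2-tert-butoxy-2-oxoethyl)-4-methoxy-3,3-dimethyl-6-oxocyclohexa-1,4-diene-1-carboxylate
Conditions: TMSCHN2, MeOH/toluene, 0 °C to rt
Reagents that add atoms: trimethylsilyldiazomethane, C[Si](C)(C)C=[N+]=[N-]
Why: O-Methylation of an enolised cyclic 1,3-dione by a diazoalkane should take the C3 oxygen, which is not hydrogen-bonded to the adjacent C8a ester, in the way the 4-hydroxyl of 2,4-dihydroxybenzoates is methylated selectively.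

Step 6
Reactants: 9 tert-butyl 2-(2-tert-butoxy-2-oxoethyl)-4-methoxy-3,3-dimethyl-6-oxocyclohexa-1,4-diene-1-carboxylate
Product: 11 6-methoxy-5,5-dimethyl-1H-isochromene-1,3,8(4H,5H)-trione, via diacid 10 (not isolated)
Conditions: CF3CO2H, CH2Cl2, rt; evaporate without heating; (CF3CO)2O, CH2Cl2, 0 °C to rt
Reagents that add atoms: none
Why: Acidolysis of both tert-butyl esters (E1 loss of 2-methylpropene) in the absence of water leaves the enol ether intact, and dehydration of the resulting 1,5-diacid with a carboxylic anhydride is the usual way to six-membered homophthalic-type anhydrides.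

Step 7
Reactants: 11 6-methoxy-5,5-dimethyl-1H-isochromene-1,3,8(4H,5H)-trione; 12 isopropenyl acetate
Product: 15 7-acetyl-6,8-dihydroxy-3-methoxy-4,4-dimethylnaphthalen-1(4H)-one, via diketo acid 13 (not isolated), via cyclic triketone 14 (not isolated)
Conditions: AlCl3 (4 equiv), ClCH2CH2Cl, 0 °C; then 12 (1.2 equiv), 60 °C; ice/aq. HCl
Reagents that add atoms: none
Why: Proposed new method: AlCl3 opens anhydride 11 at its unconjugated C6 carbonyl to an acylium-type complex that acylates the CH2 terminus of 12, the acetyl group of 12 is released, and the aluminium β-diketonate of 13 holds the future C7 between two carbonyls. The C8 carboxyl, activated by AlCl3 or as a mixed anhydride, then acylates C7 in a 6-exo-trig (5+1) closure to triketone 14, which already contains the C4a=C8a bond and enolises at C6 and C8 to aromatic ring A. The closest known reaction is the AlCl3-mediated diacylation of isopropenyl acetate by succinic, glutaric, maleic and phthalic anhydrides to 2-acetylcycloalkane-1,3-diones; a glutaconic anhydride fused to a dienone has not been used. No stereocentre is formed. The step needs both acylations on the acetone carbon C7 and none on C2 of ring B: after the first C–C bond the diketonate carbon sits five atoms from the second acyl group, so closure is intramolecular, and C2 is deactivated because AlCl3 coordinates the C1 carbonyl of the vinylogous ester.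

Step 8
Reactants: 15 7-acetyl-6,8-dihydroxy-3-methoxy-4,4-dimethylnaphthalen-1(4H)-one
Product: 16 7-acetyl-3,6,8-trihydroxy-4,4-dimethylnaphthalen-1(4H)-one
Conditions: 2 M aq. HCl, THF, 50 °C
Reagents that add atoms: water, O
Why: Acid hydrolysis of the vinylogous methyl ester (conjugate addition of water at C3, loss of methanol) frees the cyclic 1,3-dione as its enol, while the phenols and the aryl ketone are inert.

Step 9
Reactants: 16 7-acetyl-3,6,8-trihydroxy-4,4-dimethylnaphthalen-1(4H)-one (two equivalents); 17 formaldehyde
Product: 19 2,2'-methylenebis[7-acetyl-3,6,8-trihydroxy-4,4-dimethylnaphthalen-1(4H)-one], via methylidene trione 18 (not isolated)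
Conditions: 37% aq. CH2O (0.5 equiv), K2CO3 (0.2 equiv), MeOH/H2O, rt
Reagents that add atoms: none
Why: Knoevenagel condensation of the acidic C2 of the cyclic 1,3-dione with formaldehyde, then Michael addition of a second dione to the 2-methylidene trione, is the standard route to methylene-bridged acylphloroglucinol and filicinic acid dimers, and C2 reacts ahead of the acyl-deactivated, peri-hindered aromatic C5.

**Compound list**

1 | di-tert-butyl 3-oxopentanedioate | CC(C)(C)OC(=O)CC(=O)CC(=O)OC(C)(C)C | starting material
2 | di-tert-butyl penta-2,3-dienedioate (racemic) | CC(C)(C)OC(=O)C=C=CC(=O)OC(C)(C)C | intermediate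
3 | methyl 2-methylpropanoate | COC(=O)C(C)C | starting material
4 | lithium 1-methoxy-2-methylprop-1-en-1-olate (not isolated) | COC(O[Li])=C(C)C | intermediate
5 | di-tert-butyl 3-(1-methoxy-2-methyl-1-oxopropan-2-yl)pent-2-enedioate (E/Z mixture) | COC(=O)C(C)(C)C(=CC(=O)OC(C)(C)C)CC(=O)OC(C)(C)C | intermediate
6 | acetyl chloride | CC(=O)Cl | starting material
7 | di-tert-butyl 2-acetyl-3-(1-methoxy-2-methyl-1-oxopropan-2-yl)pent-2-enedioate (mixture of alkene and enol tautomers) | COC(=O)C(C)(C)C(CC(=O)OC(C)(C)C)=C(C(C)=O)C(=O)OC(C)(C)C | intermediate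
8 | tert-butyl 2-(2-tert-butoxy-2-oxoethyl)-3,3-dimethyl-4,6-dioxocyclohex-1-ene-1-carboxylate | CC(C)(C)OC(=O)CC1=C(C(=O)OC(C)(C)C)C(=O)CC(=O)C1(C)C | intermediate
9 | tert-butyl 2-(2-tert-butoxy-2-oxoethyl)-4-methoxy-3,3-dimethyl-6-oxocyclohexa-1,4-diene-1-carboxylate | COC1=CC(=O)C(C(=O)OC(C)(C)C)=C(CC(=O)OC(C)(C)C)C1(C)C | intermediate
10 | 2-(carboxymethyl)-4-methoxy-3,3-dimethyl-6-oxocyclohexa-1,4-diene-1-carboxylic acid (not isolated) | COC1=CC(=O)C(C(=O)O)=C(CC(=O)O)C1(C)C | intermediate
11 | 6-methoxy-5,5-dimethyl-1H-isochromene-1,3,8(4H,5H)-trione | COC1=CC(=O)C2=C(CC(=O)OC2=O)C1(C)C | intermediate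
12 | isopropenyl acetate (prop-1-en-2-yl acetate) | CC(=C)OC(C)=O | starting material
13 | 2-(2,4-dioxopentyl)-4-methoxy-3,3-dimethyl-6-oxocyclohexa-1,4-diene-1-carboxylic acid (not isolated) | COC1=CC(=O)C(C(=O)O)=C(CC(=O)CC(C)=O)C1(C)C | intermediate
14 | 7-acetyl-3-methoxy-4,4-dimethyl-5,7-dihydronaphthalene-1,6,8(4H)-trione (not isolated) | COC1=CC(=O)C2=C(CC(=O)C(C(C)=O)C2=O)C1(C)C | intermediate
15 | 7-acetyl-6,8-dihydroxy-3-methoxy-4,4-dimethylnaphthalen-1(4H)-one | COC1=CC(=O)c2c(O)c(C(C)=O)c(O)cc2C1(C)C | intermediate
16 | 7-acetyl-3,6,8-trihydroxy-4,4-dimethylnaphthalen-1(4H)-one | CC(=O)c1c(O)cc2c(c1O)C(=O)C=C(O)C2(C)C | intermediate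
17 | formaldehyde | C=O | starting material
18 | 7-acetyl-6,8-dihydroxy-4,4-dimethyl-2-methylidenenaphthalene-1,3(2H,4H)-dione (not isolated) | CC(=O)c1c(O)cc2c(c1O)C(=O)C(=C)C(=O)C2(C)C | intermediate
19 | 2,2'-methylenebis[7-acetyl-3,6,8-trihydroxy-4,4-dimethylnaphthalen-1(4H)-one] | CC(=O)c1c(O)cc2c(c1O)C(=O)C(CC1=C(O)C(C)(C)c3cc(O)c(C(C)=O)c(O)c3C1=O)=C(O)C2(C)C | target

**Step count**

Total steps: 9. Longest linear sequence: 9 (from 1 to 19).

**Steps most likely to fail**

Step 7 (labelled). Under AlCl3 the anhydride may enolise at its C5 methylene and acylate itself, or the sequence may stop after the first acylation without ring closure. The fallback uses known chemistry only, sets out from 11 and returns at 15. Methanolysis of 11 at the unconjugated carbonyl (MeOH, rt) should give the half ester 4-methoxy-2-(2-methoxy-2-oxoethyl)-3,3-dimethyl-6-oxocyclohexa-1,4-diene-1-carboxylic acid F1. Activation of its C8 carboxyl with 1,1'-carbonyldiimidazole and acylation of the lithium enolate of acetone (LiN(iPr)2, THF, −78 °C) should give the β-diketone methyl 2-[5-methoxy-6,6-dimethyl-3-oxo-2-(3-oxobutanoyl)cyclohexa-1,4-dien-1-yl]acetate F2. NaOMe in MeOH should then close ring A by Claisen condensation of the diketone carbon C7 onto the side-chain ester, and triketone 14 enolises to 15.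

Step 4. Proton transfer may quench the terminal carbanion of the dianion, or the enolate oxygen may be acylated instead of C2. The fallback sets out from 2 and returns at 9. A KOtBu-mediated Michael–Claisen annulation of 2 with 3-methylbutan-2-one (tBuOH/THF, rt to 60 °C) adds through the more substituted enolate carbon and closes the methyl ketone onto either tert-butyl ester, as in the preparation of 4,4-dimethylcyclohexane-1,3-dione from this ketone and an acrylate. It should give tert-butyl 2-(6,6-dimethyl-3,5-dioxocyclohex-1-en-1-yl)acetate F3. TMSCHN2 should give the cross-conjugated enol ether tert-butyl 2-(5-methoxy-6,6-dimethyl-3-oxocyclohexa-1,4-dien-1-yl)acetate F4. Deprotonation of the side-chain CH2 (LiN(iPr)2, THF, −78 °C) and trapping with Boc2O should acylate the dienolate at the ketone α-carbon C8a, the position at which the anion of Hagemann's ester reacts, to give 9.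

Step 3. The ambident glutaconate anion may be acylated on oxygen, or the C-acyl product may lactonise to a 2-pyranone. The fallback sets out from 5 and returns at 7. The lithium dienolate of 5 (LiN(iPr)2, THF, −78 °C) should add to acetaldehyde at its α-carbon to give the alcohol di-tert-butyl 4-(1-hydroxyethyl)-3-(1-methoxy-2-methyl-1-oxopropan-2-yl)pent-2-enedioate F5 (mixture of stereoisomers). Dess–Martin periodinane then oxidises it to 7.

**Further compounds**

F1 | step 7 | 4-methoxy-2-(2-methoxy-2-oxoethyl)-3,3-dimethyl-6-oxocyclohexa-1,4-diene-1-carboxylic acid | COC(=O)CC1=C(C(O)=O)C(=O)C=C(OC)C1(C)C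
F2 | step 7 | methyl 2-[5-methoxy-6,6-dimethyl-3-oxo-2-(3-oxobutanoyl)cyclohexa-1,4-dien-1-yl]acetate | COC(=O)CC1=C(C(=O)CC(C)=O)C(=O)C=C(OC)C1(C)C
F3 | step 4 | tert-butyl 2-(6,6-dimethyl-3,5-dioxocyclohex-1-en-1-yl)acetate | CC(C)(C)OC(=O)CC1=CC(=O)CC(=O)C1(C)C
F4 | step 4 | tert-butyl 2-(5-methoxy-6,6-dimethyl-3-oxocyclohexa-1,4-dien-1-yl)acetate | COC1=CC(=O)C=C(CC(=O)OC(C)(C)C)C1(C)C
F5 | step 3 | di-tert-butyl 4-(1-hydroxyethyl)-3-(1-methoxy-2-methyl-1-oxopropan-2-yl)pent-2-enedioate | COC(=O)C(C)(C)C(=CC(=O)OC(C)(C)C)C(C(C)O)C(=O)OC(C)(C)C
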